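Ring atoms are numbered as in the systematic names of the intermediates: C1 (oxygen-bearing), C2 (methyl), C3 (oxymethyl-bearing), C4 (three-carbon diol side chain), C5 (methylene). Arm atoms carry primes (C1′ ester carbonyl to C6′ methyl).

## Analysis of the target

Target 22 has one carbocycle, a cyclopentane, and no other ring. Its four contiguous stereocentres C1–C4 are all-trans (1R,2R,3S,4R), so the substituents alternate between the two faces. The C1 oxygen and the oxygen of the C3 hydroxymethyl group are esterified by the same acid, (3S,4E)-4-formyl-3-(2-oxoethyl)hex-4-enoic acid. The molecule therefore has six stereocentres: four on the ring and one, C3′, in each arm, at least five bonds from the nearest ring stereocentre and out of reach of relay from the core. Each arm holds a saturated aldehyde and an E-configured trisubstituted enal (C6′ methyl trans to formyl), and the core holds a free 1,3-diol. The four aldehydes can enolise, undergo aldol reactions or form acetals with the diol, and the two esters exclude strong base or hydride late in the route. The difficulty is to make the same sensitive, stereodefined arm twice independently of the core chirality, to keep four aldehydes masked to the last step, and to place the C1 oxygen trans to the C2 methyl, which a selective hydride reduction does not deliver. The plan rests on one feature: in each arm C3′ is β to the ester carbonyl C1′ and bonded to the alkenyl carbon C4′, so C3′–C4′ is the bond of a conjugate alkenylation of a pent-2-enoate, and it occurs twice.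

## Retrosynthetic reasoning

**22 to 21.** No skeletal bond is cut. The four aldehydes are carried as dimethyl acetals and the diol as an isopropylidene ketal in 21. All five are O,O-acetals cleaved by one mechanism, so a single hydrolysis ends the route, and all are inert to the basic and organometallic steps before it.

**21 to 15 and two molecules of 20.** Both C3′–C4′ bonds are cut. This is the only bond in the arm whose formation creates the stereocentre while joining achiral pieces. Cutting the ester C–O bonds would require the whole arm as an enantiopure acid, and cutting C2′–C3′ would require enolate chemistry beside masked aldehydes. The gain is two C–C bonds and two stereocentres in one operation on bis-enoate 15, with the enal geometry delegated to boronate 20. The forward reaction must transfer the alkenyl group from boron to the β-carbon of each (E)-enoate with ligand-controlled face selection and retention of alkene geometry.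

**15 to 12 and two molecules of 14.** Both C2′=C3′ bonds are cut as olefinations of the bis(phosphonoacetate) 12 with aldehyde 14. A stabilised phosphonate gives the E geometry the conjugate addition needs. Aldehyde 14 comes from ester 13 by partial reduction.

**12 to 10 and two molecules of 11.** The two ester C–O bonds are cut, and at ring C1 it is the alkyl–oxygen bond that is formed in the forward sense. Hydride reduction of ketone 8 is selective only for the alcohol cis to the C2 methyl, the wrong C1 epimer. Diol 10 is therefore taken with that configuration on purpose, and esterification with acid 11 by an SN2 process with inversion corrects C1 while it installs the phosphonate. The primary hydroxyl is acylated in the same operation.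

**10 to 8 (through 9).** The C1 hydroxyl comes from the ketone, and the hydroxymethyl oxygen from a C–Si bond. The silyl group is a masked hydroxyl that tolerates organometallic introduction and is oxidised with retention.

**8 to 6 (through 7).** The C3–CH2 and C2–CH3 bonds are cut. Conjugate addition to enone 6 and alkylation of enolate 7 set C3 and C2 trans to each other and to C4 by substrate control.

**6 to 5, 4, 3, then 1 and 2.** The three side-chain carbons come from malonate 2, joined to the ring by allylic alkylation with net retention. The stereocentre is bought with monoacetate 1, an article of commerce in enantiopure form. Its carbinol carbon becomes the carbonyl of 6 and later ring C1.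

**20 to 19, 18, then 16 (through 17).** The C–B bond replaces a C–Br bond with retention. Bromo enal 18 arises from crotonaldehyde 16 by bromination and dehydrobromination, which leaves formyl trans to methyl, the geometry of the target enal.

## Alternatives that were turned down

**Alternative 1:** The ring is disconnected between C3 and C4. The acyclic aldehyde A2 already carries the C2 methyl and the C1 silyloxy group and ends in an alkylidene malonate. A chiral secondary amine (prolinol silyl ether type, carboxylic acid cocatalyst) would convert it into an enamine that closes the ring by a 5-exo-trig Michael addition to give the all-trans formyl malonate A1.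
- For: ring, one C–C bond and two stereocentres arise in one metal-free step. The formyl and malonate groups are the future hydroxymethyl and diol carbons. The formyl-bearing centre can epimerise to the trans isomer. The C1 oxygen has the right configuration from the start, a real advantage over the chosen route, which must invert C1.
- Against: A2 needs its own stereocontrolled synthesis of the methyl/silyloxy pair (estimated six to eight steps). The closure sets two centres against two existing ones, so catalyst and substrate preferences may not coincide. The β-branched aldehyde is a slow enamine partner.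
- Comparison: the plan ends at a protected core and leaves the arms, with two stereocentres and all the sensitive functionality, to a separate enantiopure synthesis and two esterifications. The chosen route reaches core diol 10 in six steps by substrate control and spends its one uncertain step where the repeated motif pays twice.

**Alternative 2:** The C2=C3 bond of a cyclopentene is disconnected, as a ring contraction of a terpene. (R)-Limonene A5, after conversion of its isopropenyl group into the ketal-protected 1,3-diol, would be cleaved at the ring alkene to keto aldehyde A4. An ammonium carboxylate would condense the aldehyde α-carbon with the methyl ketone to give the cyclopentene carbaldehyde A3.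
- For: the cheapest chiral starting material of all routes considered, C4 taken from the pool, methyl and formyl carbons placed by a robust condensation, no transition metal. On cost and scalability of the opening steps it is stronger than the chosen route.
- Against: in A3 ring C1 is a bare methylene. Its oxygen would need an allylic oxidation that must choose between C1, the C2 methyl and the C4 methine and also be face-selective. The tetrasubstituted C2=C3 bond must then be saturated with C2 and C3 trans to each other and to C4; neither hydrogenation (cis addition) nor conjugate reduction with protonation offers a reliable handle.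
- Comparison: three of four ring stereocentres stay open after the key step and the arms are not addressed. The chosen route sets C2 and C3 in one flask with the known trans preference.

**Alternative 3:** The core is disconnected at the C3–CH2 and C2–CH3 bonds, after catalytic desymmetrisation of the meso diacetate A7 by asymmetric allylic alkylation. The key step is the copper-catalysed 1,4-addition of a silylmethyl Grignard reagent to the derived enone (6 of the present route) with methylation of the enolate, giving the all-trans ketone A6, identical with 8.
- For: two bonds and two stereocentres in one flask under substrate control with firm precedent. As a key step it is more certain than the one chosen, which is why the same transformation serves here as step 5.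
- Against: as a strategy it leaves the arms to a separate asymmetric synthesis of an enantiopure acid and two esterifications, and does not use the repeated C3′–C4′ bond. The catalytic desymmetrisation adds an enantioselective step where monoacetate 1 can be bought.
- Comparison: the chosen strategy keeps this core chemistry and adds one two-directional operation that builds both arm stereocentres from achiral two-, three- and four-carbon pieces. It gives up certainty in that one step, and its fallback (an auxiliary-made arm acid) is what this alternative would have needed from the outset.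

Key step: step 13

Remark on the chemistry: the (R) hand of the bisphosphine in step 13 is assigned from the accepted face-selection model for (E)-enoates, in which the (S) ligand delivers the group to the re face of the β-carbon; the assignment would be confirmed on a simple model ester before use.

## Route

Step 1
Reactants: 1 (1S,4R)-cis-4-acetoxycyclopent-2-en-1-ol; 2 dimethyl malonate
Product: 3 dimethyl 2-[(1R,4S)-4-hydroxycyclopent-2-en-1-yl]malonate
Conditions: NaH, Pd(PPh3)4 (3 mol %), THF, 0 → 50 °C
Reagents that add atoms: none
Why: Tsuji–Trost allylic alkylation: zerovalent palladium ionises the acetate with inversion and the malonate anion attacks the π-allyl terminus remote from the hydroxyl on the face opposite to palladium, so the C–C bond forms with net retention, cis to the hydroxyl. The free hydroxyl is not a leaving group, so the carbinol centre of 1 is carried over unchanged.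

Step 2
Reactants: 3 dimethyl 2-[(1R,4S)-4-hydroxycyclopent-2-en-1-yl]malonate
Product: 4 2-[(1R,4S)-4-hydroxycyclopent-2-en-1-yl]propane-1,3-diol
Conditions: LiAlH4, THF, 0 °C → reflux; aqueous NaOH work-up
Reagents that add atoms: none
Why: Hydride reduction of both esters of a monosubstituted malonate gives the 2-substituted propane-1,3-diol. The alkene and the allylic alcohol are inert and no stereocentre is touched.

Step 3
Reactants: 4 2-[(1R,4S)-4-hydroxycyclopent-2-en-1-yl]propane-1,3-diol
Product: 5 (1S,4R)-4-(2,2-dimethyl-1,3-dioxan-5-yl)cyclopent-2-en-1-ol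
Conditions: 2,2-dimethoxypropane, pyridinium p-toluenesulfonate (cat.), acetone, rt
Reagents that add atoms: 2,2-dimethoxypropane, COC(C)(C)OC
Why: Transketalisation closes the six-membered 1,3-dioxane across the only 1,3-diol. The ring hydroxyl cannot join a ring of reasonable size, and a mixed ketal formed there is lost on aqueous work-up.

Step 4
Reactants: 5 (1S,4R)-4-(2,2-dimethyl-1,3-dioxan-5-yl)cyclopent-2-en-1-ol
Product: 6 (R)-4-(2,2-dimethyl-1,3-dioxan-5-yl)cyclopent-2-en-1-one
Conditions: MnO2 (activated, excess), CH2Cl2, rt
Reagents that add atoms: none
Why: Chemoselective oxidation of a secondary allylic alcohol to the enone under neutral conditions, which spare the ketal and the C4 stereocentre (γ to the carbonyl and at risk only under base).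

Step 5
Reactants: 6 (R)-4-(2,2-dimethyl-1,3-dioxan-5-yl)cyclopent-2-en-1-one
Product: 8 (2R,3S,4S)-4-(2,2-dimethyl-1,3-dioxan-5-yl)-3-{[dimethyl(propan-2-yloxy)silyl]methyl}-2-methylcyclopentan-1-one, via chloromagnesium enolate 7 (not isolated)
Conditions: (i-PrO)Me2SiCH2MgCl (from (i-PrO)Me2SiCH2Cl and Mg, THF), CuBr·SMe2 (10 mol %), THF, −78 °C; then MeI, DMPU, −78 → −20 °C
Reagents that add atoms: (isopropoxydimethylsilyl)methylmagnesium chloride, CC(C)O[Si](C)(C)C[Mg]Cl; iodomethane, CI
Why: Tandem conjugate addition–enolate alkylation: the copper-catalysed 1,4-addition occurs on the enone face opposite to the C4 dioxanyl group (3,4-trans) and the regiodefined enolate 7 is methylated at C2 anti to the new C3 substituent (2,3-trans). C2 stays epimerisable and the all-trans isomer is also the thermodynamic one.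

Step 6
Reactants: 8 (2R,3S,4S)-4-(2,2-dimethyl-1,3-dioxan-5-yl)-3-{[dimethyl(propan-2-yloxy)silyl]methyl}-2-methylcyclopentan-1-one
Product: 10 (1S,2R,3S,4R)-4-(2,2-dimethyl-1,3-dioxan-5-yl)-3-(hydroxymethyl)-2-methylcyclopentan-1-ol, via silyl alcohol 9 (not isolated)
Conditions: LiBH(s-Bu)3, THF, −78 °C; then KF, KHCO3, 30 % H2O2, MeOH–THF, 0 °C → rt
Reagents that add atoms: hydrogen peroxide, OO
Why: The bulky borohydride attacks the ketone on the face opposite to the adjacent C2 methyl and gives the alcohol cis to that methyl, the usual outcome for 2,3-trans-disubstituted cyclopentanones. The peroxide work-up that destroys the borane also performs the Tamao oxidation of the alkoxysilane, turning C–Si into C–OH with retention at carbon.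

Step 7
Reactants: 10 (1S,2R,3S,4R)-4-(2,2-dimethyl-1,3-dioxan-5-yl)-3-(hydroxymethyl)-2-methylcyclopentan-1-ol; 11 2-(diethoxyphosphoryl)acetic acid
Product: 12 (1R,2R,3S,4R)-3-({[2-(diethoxyphosphoryl)acetyl]oxy}methyl)-4-(2,2-dimethyl-1,3-dioxan-5-yl)-2-methylcyclopentyl 2-(diethoxyphosphoryl)acetate
Conditions: 11 (2.6 equiv), PPh3, diisopropyl azodicarboxylate, toluene, 0 °C → rt
Reagents that add atoms: none
Why: Twofold Mitsunobu esterification: the primary alcohol is esterified and the secondary oxyphosphonium ion is displaced by the carboxylate of this fairly strong acid in an SN2 reaction with inversion, which converts the 1,2-cis alcohol into the all-trans ester. The carboxylate is alkylated, so no activated acyl species meets the acidic methylene.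

Step 8
Reactants: 13 methyl 3,3-dimethoxypropanoate
Product: 14 3,3-dimethoxypropanal
Conditions: i-Bu2AlH (1.05 equiv), CH2Cl2, −78 °C; aqueous potassium sodium tartrate; used at once
Reagents that add atoms: none
Why: Partial reduction of the ester stops at the aluminium hemiacetal at low temperature and releases the aldehyde on work-up. The aldehyde is kept cold and not stored because it loses methanol easily.

Step 9
Reactants: 12 (1R,2R,3S,4R)-3-({[2-(diethoxyphosphoryl)acetyl]oxy}methyl)-4-(2,2-dimethyl-1,3-dioxan-5-yl)-2-methylcyclopentyl 2-(diethoxyphosphoryl)acetate; 14 3,3-dimethoxypropanal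
Product: 15 (1R,2R,3S,4R)-3-({[(E)-5,5-dimethoxypent-2-enoyl]oxy}methyl)-4-(2,2-dimethyl-1,3-dioxan-5-yl)-2-methylcyclopentyl (E)-5,5-dimethoxypent-2-enoate
Conditions: 14 (4 equiv), LiCl, i-Pr2NEt, MeCN, 0 °C → rt
Reagents that add atoms: none
Why: Twofold Horner–Wadsworth–Emmons olefination under Masamune–Roush conditions, where a weak amine base with lithium chelation deprotonates the phosphonoacetates but spares the β-alkoxy aldehyde and the esters. Stabilised phosphonates give the (E)-enoates.

Step 10
Reactants: 16 (E)-but-2-enal
Product: 18 (Z)-2-bromobut-2-enal, via dibromide 17 (not isolated)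
Conditions: Br2, CH2Cl2, 0 °C; then Et3N, 0 °C → rt
Reagents that add atoms: bromine, BrBr
Why: Anti addition of bromine to the enal, then amine-induced loss of HBr through the enolate of 17, gives the 2-bromo enal. The elimination is under thermodynamic control and places formyl trans to methyl (Z because bromine outranks formyl).

Step 11
Reactants: 18 (Z)-2-bromobut-2-enal
Product: 19 (Z)-2-bromo-1,1-dimethoxybut-2-ene
Conditions: HC(OMe)3, MeOH, p-TsOH·H2O (cat.), rt
Reagents that add atoms: trimethyl orthoformate, COC(OC)OC; methanol, CO
Why: Acid-catalysed acetalisation with the orthoester as water scavenger; the alkene geometry is unaffected and the aldehyde is masked for the two metal-catalysed steps that follow.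

Step 12
Reactants: 19 (Z)-2-bromo-1,1-dimethoxybut-2-ene
Product: 20 (E)-2-(1,1-dimethoxybut-2-en-2-yl)-4,4,5,5-tetramethyl-1,3,2-dioxaborolane
Conditions: B2pin2, PdCl2(PPh3)2 (3 mol %), PPh3, KOPh, toluene, 50 °C
Reagents that add atoms: bis(pinacolato)diboron, CC1(C)OB(OC1(C)C)B1OC(C)(C)C(C)(C)O1
Why: Miyaura borylation of an alkenyl bromide: oxidative addition, exchange with phenoxide, transmetalation with the diboron and reductive elimination all go with retention, so boron ends up cis to the methyl as bromine was.

Step 13
Reactants: 15 (1R,2R,3S,4R)-3-({[(E)-5,5-dimethoxypent-2-enoyl]oxy}methyl)-4-(2,2-dimethyl-1,3-dioxan-5-yl)-2-methylcyclopentyl (E)-5,5-dimethoxypent-2-enoate; 20 (E)-2-(1,1-dimethoxybut-2-en-2-yl)-4,4,5,5-tetramethyl-1,3,2-dioxaborolane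
Product: 21 (1R,2R,3S,4R)-3-({[(3S,4E)-3-(2,2-dimethoxyethyl)-4-(dimethoxymethyl)hex-4-enoyl]oxy}methyl)-4-(2,2-dimethyl-1,3-dioxan-5-yl)-2-methylcyclopentyl (3S,4E)-3-(2,2-dimethoxyethyl)-4-(dimethoxymethyl)hex-4-enoate
Conditions: 20 (4 equiv), [Rh(OH)((R)-binap)]2 (preformed from [Rh(OH)(cod)]2 and (R)-BINAP, 5 mol % Rh per enoate), K3PO4 (aq), 1,4-dioxane–H2O (10:1), degassed, 50 °C
Reagents that add atoms: none
Why: Boronate 20, activated by hydroxide, transmetalates to the hydroxo complex of monovalent rhodium and gives an alkenylrhodium species with retention of alkene geometry; the (E)-enoate coordinates and inserts into the Rh–C bond with carbon delivered to C3′, and water protonates the oxa-π-allyl rhodium enolate at C2′, releasing the product and regenerating Rh–OH. The closest known reaction type is the Hayashi–Miyaura asymmetric 1,4-addition of alkenylboron reagents to acyclic (E)-α,β-unsaturated esters; what is stretched is the α-branched, acetal-bearing alkenyl group and the need for the event to occur twice in one molecule. No ring is closed. Each new stereocentre (C3′ of each arm) is set by the chiral bisphosphine alone: with the (R) ligand the alkenyl group is expected on the si face of C3′, which gives the (S) configuration in both arms. The step needs face selection at two β-carbons, 1,4-addition in preference to attack at the ester, and retention of the donor geometry. The substrate secures this because the enoates lie four or more bonds from the ring stereocentres and far from each other, so each addition is an independent catalyst-controlled event, because acceptor and donor geometries are fixed beforehand, and because all four aldehyde carbons are base-stable acetals. The bisphosphine complex is preformed because a cyclooctadiene–rhodium hydroxide left in solution, or combined with a chiral diene it does not release, would catalyse an unselective background addition.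

Step 14
Reactants: 21 (1R,2R,3S,4R)-3-({[(3S,4E)-3-(2,2-dimethoxyethyl)-4-(dimethoxymethyl)hex-4-enoyl]oxy}methyl)-4-(2,2-dimethyl-1,3-dioxan-5-yl)-2-methylcyclopentyl (3S,4E)-3-(2,2-dimethoxyethyl)-4-(dimethoxymethyl)hex-4-enoate
Product: 22 (1R,2R,3S,4R)-4-(1,3-dihydroxypropan-2-yl)-3-({[(3S,4E)-4-formyl-3-(2-oxoethyl)hex-4-enoyl]oxy}methyl)-2-methylcyclopentyl (3S,4E)-4-formyl-3-(2-oxoethyl)hex-4-enoate
Conditions: 2 M aq. HCl–THF (1:3), 0 °C → rt; NaHCO3 quench
Reagents that add atoms: water, O
Why: Acid-catalysed hydrolysis of the four dimethyl acetals and the isopropylidene ketal through oxocarbenium ions, driven by the large excess of water. The esters and the E enals should survive dilute acid at this temperature, and none of the six stereocentres is α to a carbonyl group, so none can epimerise by enolisation.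

## Compound list

1 | (1S,4R)-cis-4-acetoxycyclopent-2-en-1-ol | O[C@@H]1C=C[C@H](OC(C)=O)C1 | starting material
2 | dimethyl malonate | COC(=O)CC(=O)OC | starting material
3 | dimethyl 2-[(1R,4S)-4-hydroxycyclopent-2-en-1-yl]malonate | O[C@@H]1C=C[C@H](C(C(=O)OC)C(=O)OC)C1 | intermediate
4 | 2-[(1R,4S)-4-hydroxycyclopent-2-en-1-yl]propane-1,3-diol | O[C@@H]1C=C[C@H](C(CO)CO)C1 | intermediate
5 | (1S,4R)-4-(2,2-dimethyl-1,3-dioxan-5-yl)cyclopent-2-en-1-ol | O[C@@H]1C=C[C@H](C2COC(C)(C)OC2)C1 | intermediate
6 | (R)-4-(2,2-dimethyl-1,3-dioxan-5-yl)cyclopent-2-en-1-one | O=C1C=C[C@H](C2COC(C)(C)OC2)C1 | intermediate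
7 | chloromagnesium (3S,4S)-4-(2,2-dimethyl-1,3-dioxan-5-yl)-3-{[dimethyl(propan-2-yloxy)silyl]methyl}cyclopent-1-en-1-olate | CC(C)O[Si](C)(C)C[C@@H]1C=C(O[Mg]Cl)C[C@H]1C2COC(C)(C)OC2 | intermediate
8 | (2R,3S,4S)-4-(2,2-dimethyl-1,3-dioxan-5-yl)-3-{[dimethyl(propan-2-yloxy)silyl]methyl}-2-methylcyclopentan-1-one (all-trans) | CC(C)O[Si](C)(C)C[C@@H]1[C@@H](C)C(=O)C[C@H]1C2COC(C)(C)OC2 | intermediate
9 | (1S,2R,3S,4S)-4-(2,2-dimethyl-1,3-dioxan-5-yl)-3-{[dimethyl(propan-2-yloxy)silyl]methyl}-2-methylcyclopentan-1-ol (hydroxyl cis to the C2 methyl) | CC(C)O[Si](C)(C)C[C@@H]1[C@@H](C)[C@@H](O)C[C@H]1C2COC(C)(C)OC2 | intermediate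
10 | (1S,2R,3S,4R)-4-(2,2-dimethyl-1,3-dioxan-5-yl)-3-(hydroxymethyl)-2-methylcyclopentan-1-ol (ring hydroxyl cis to the C2 methyl) | OC[C@@H]1[C@@H](C)[C@@H](O)C[C@H]1C2COC(C)(C)OC2 | intermediate
11 | 2-(diethoxyphosphoryl)acetic acid (diethylphosphonoacetic acid) | CCOP(=O)(CC(=O)O)OCC | starting material
12 | (1R,2R,3S,4R)-3-({[2-(diethoxyphosphoryl)acetyl]oxy}methyl)-4-(2,2-dimethyl-1,3-dioxan-5-yl)-2-methylcyclopentyl 2-(diethoxyphosphoryl)acetate | CCOP(=O)(OCC)CC(=O)OC[C@@H]1[C@@H](C)[C@H](OC(=O)CP(=O)(OCC)OCC)C[C@H]1C2COC(C)(C)OC2 | intermediate
13 | methyl 3,3-dimethoxypropanoate | COC(=O)CC(OC)OC | starting material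
14 | 3,3-dimethoxypropanal | COC(OC)CC=O | intermediate
15 | (1R,2R,3S,4R)-3-({[(E)-5,5-dimethoxypent-2-enoyl]oxy}methyl)-4-(2,2-dimethyl-1,3-dioxan-5-yl)-2-methylcyclopentyl (E)-5,5-dimethoxypent-2-enoate | COC(OC)C/C=C/C(=O)OC[C@@H]1[C@@H](C)[C@H](OC(=O)/C=C/CC(OC)OC)C[C@H]1C2COC(C)(C)OC2 | intermediate
16 | (E)-but-2-enal (crotonaldehyde) | C/C=C/C=O | starting material
17 | (2R*,3S*)-2,3-dibromobutanal (racemic anti adduct, one enantiomer drawn) | C[C@H](Br)[C@H](Br)C=O | intermediate
18 | (Z)-2-bromobut-2-enal | C/C=C(\Br)C=O | intermediate
19 | (Z)-2-bromo-1,1-dimethoxybut-2-ene | C/C=C(\Br)C(OC)OC | intermediate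
20 | (E)-2-(1,1-dimethoxybut-2-en-2-yl)-4,4,5,5-tetramethyl-1,3,2-dioxaborolane (methyl cis to boron) | C/C=C(\B1OC(C)(C)C(C)(C)O1)C(OC)OC | intermediate
21 | (1R,2R,3S,4R)-3-({[(3S,4E)-3-(2,2-dimethoxyethyl)-4-(dimethoxymethyl)hex-4-enoyl]oxy}methyl)-4-(2,2-dimethyl-1,3-dioxan-5-yl)-2-methylcyclopentyl (3S,4E)-3-(2,2-dimethoxyethyl)-4-(dimethoxymethyl)hex-4-enoate | C/C=C(/C(OC)OC)[C@@H](CC(OC)OC)CC(=O)OC[C@@H]1[C@@H](C)[C@H](OC(=O)C[C@H](CC(OC)OC)/C(C(OC)OC)=C\C)C[C@H]1C2COC(C)(C)OC2 | intermediate
22 | (1R,2R,3S,4R)-4-(1,3-dihydroxypropan-2-yl)-3-({[(3S,4E)-4-formyl-3-(2-oxoethyl)hex-4-enoyl]oxy}methyl)-2-methylcyclopentyl (3S,4E)-4-formyl-3-(2-oxoethyl)hex-4-enoate | C/C=C(/C=O)[C@@H](CC=O)CC(=O)OC[C@@H]1[C@@H](C)[C@H](OC(=O)C[C@H](CC=O)/C(C=O)=C\C)C[C@H]1C(CO)CO | target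

## Step count and least certain steps

Total: 14 steps. Longest linear sequence: 10 steps (1 to 7, 9, 13, 14) from monoacetate 1.

**Step 13 (key step).** Insertion of the hindered, α-branched alkenylrhodium into a β-alkyl enoate may be slow. Protodeboronation and β-methoxide elimination from the alkenylrhodium (an acetal oxygen sits β to rhodium) can then consume the donor, so conversion may stall after one arm. Incomplete face selection at either site would give diastereomers that are hard to separate because the sites are remote. Excess 20 is planned for the first problem, since neither side reaction kills the catalyst.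
Fallback (sets out from bromide 19, with 11, 14 and 10 as further inputs, and returns at 21): the arm is built off the core under auxiliary control and attached afterwards. Acid 11, as its pivaloyl mixed anhydride, acylates lithiated (R)-4-phenyloxazolidin-2-one to give (R)-3-[2-(diethoxyphosphoryl)acetyl]-4-phenyloxazolidin-2-one F1. Horner–Wadsworth–Emmons reaction with 14 (LiCl, i-Pr2NEt) gives (R)-3-[(E)-5,5-dimethoxypent-2-enoyl]-4-phenyloxazolidin-2-one F2. Bromide 19 is lithiated (t-BuLi, Et2O, −78 °C), transmetalated with MgBr2·OEt2 and added to F2 with CuBr·SMe2. The chelated syn-s-cis imide is attacked on the face opposite to the phenyl group, the si face of C3′, to give (R)-3-[(3S,4E)-3-(2,2-dimethoxyethyl)-4-(dimethoxymethyl)hex-4-enoyl]-4-phenyloxazolidin-2-one F3. LiOH/H2O2 removes the auxiliary and gives (3S,4E)-3-(2,2-dimethoxyethyl)-4-(dimethoxymethyl)hex-4-enoic acid F4. Twofold Mitsunobu esterification of diol 10 with F4 (inversion at ring C1 as in step 7) gives 21.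

**Step 7.** Elimination can compete with substitution at the activated secondary centre, which has an anti-periplanar hydrogen on C2, and substitution at this hindered carbon may be incomplete.
Fallback (sets out from 9, isolated by a non-oxidative work-up of the reduction in step 6, and returns at 12): Mitsunobu reaction of 9 with 4-nitrobenzoic acid, the strongest common acid partner, gives with inversion (1R,2R,3S,4S)-4-(2,2-dimethyl-1,3-dioxan-5-yl)-3-{[dimethyl(propan-2-yloxy)silyl]methyl}-2-methylcyclopentyl 4-nitrobenzoate F5. Tamao oxidation (KF, KHCO3, H2O2) followed by K2CO3 in methanol gives (1R,2R,3S,4R)-4-(2,2-dimethyl-1,3-dioxan-5-yl)-3-(hydroxymethyl)-2-methylcyclopentan-1-ol F6. Both hydroxyls of F6 are then acylated with 11 by carbodiimide coupling (EDC·HCl, catalytic DMAP), with retention, to give 12.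

**Step 5.** Methylation of the magnesium enolate is slow, and proton transfer between enolate and product ketone can lead to methylation at C5, double methylation or unmethylated ketone.
Fallback (sets out from 6 and returns at 8): the methyl group is installed before the conjugate addition. α-Iodination (I2, pyridine) gives (S)-4-(2,2-dimethyl-1,3-dioxan-5-yl)-2-iodocyclopent-2-en-1-one F7. Base-free Negishi coupling (MeZnCl, Pd(PPh3)4) gives (R)-4-(2,2-dimethyl-1,3-dioxan-5-yl)-2-methylcyclopent-2-en-1-one F8. The same copper-catalysed Grignard addition, protonation and equilibration of C2 with DBU to the all-trans isomer then gives 8.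

**Step 9.** Base-induced loss of methanol from aldehyde 14 may outrun olefination, and olefination of only one phosphonate would leave a mono-enoate.
Fallback (sets out from 14, with 10 as second input, and returns at 15): the olefination is done first on a simple ester under neutral conditions. Wittig reaction of 14 with methyl (triphenylphosphoranylidene)acetate gives methyl (E)-5,5-dimethoxypent-2-enoate F9. LiOH gives (E)-5,5-dimethoxypent-2-enoic acid F10. Twofold Mitsunobu esterification of 10 with F10 (inversion at ring C1) gives 15 without any acyl activation that could deconjugate the enoate.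

**Step 14.** Too little acid leaves acetals in place; too much exposure invites aldol-type condensation within the 1,5-dialdehyde arms or acetal exchange between the freed diol and the aldehydes.
Fallback (sets out from 21 and returns at 22): the unmasking is split into two operations of different mechanism. Pyridinium p-toluenesulfonate in methanol removes only the ketal, since the dimethyl acetals are degenerate in that solvent, and gives (1R,2R,3S,4R)-4-(1,3-dihydroxypropan-2-yl)-3-({[(3S,4E)-3-(2,2-dimethoxyethyl)-4-(dimethoxymethyl)hex-4-enoyl]oxy}methyl)-2-methylcyclopentyl (3S,4E)-3-(2,2-dimethoxyethyl)-4-(dimethoxymethyl)hex-4-enoate F11. The acetals are then cleaved under buffered, non-hydrolytic conditions (TMSOTf, 2,6-lutidine, CH2Cl2, 0 °C, then water) through pyridinium intermediates. The hydroxyls are silylated in passing and released in the aqueous work-up, so the free dialdehyde arms never meet aqueous acid.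

## Further compounds

F1 | step 13 | (R)-3-[2-(diethoxyphosphoryl)acetyl]-4-phenyloxazolidin-2-one | CCOP(=O)(OCC)CC(=O)N1[C@H](c2ccccc2)COC1=O
F2 | step 13 | (R)-3-[(E)-5,5-dimethoxypent-2-enoyl]-4-phenyloxazolidin-2-one | COC(OC)C/C=C/C(=O)N1[C@H](c2ccccc2)COC1=O
F3 | step 13 | (R)-3-[(3S,4E)-3-(2,2-dimethoxyethyl)-4-(dimethoxymethyl)hex-4-enoyl]-4-phenyloxazolidin-2-one | C/C=C(/C(OC)OC)[C@@H](CC(OC)OC)CC(=O)N1[C@H](c2ccccc2)COC1=O
F4 | step 13 | (3S,4E)-3-(2,2-dimethoxyethyl)-4-(dimethoxymethyl)hex-4-enoic acid | C/C=C(/C(OC)OC)[C@@H](CC(OC)OC)CC(=O)O
F5 | step 7 | (1R,2R,3S,4S)-4-(2,2-dimethyl-1,3-dioxan-5-yl)-3-{[dimethyl(propan-2-yloxy)silyl]methyl}-2-methylcyclopentyl 4-nitrobenzoate | CC(C)O[Si](C)(C)C[C@@H]1[C@@H](C)[C@H](OC(=O)c2ccc(cc2)[N+](=O)[O-])C[C@H]1C3COC(C)(C)OC3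
F6 | step 7 | (1R,2R,3S,4R)-4-(2,2-dimethyl-1,3-dioxan-5-yl)-3-(hydroxymethyl)-2-methylcyclopentan-1-ol | OC[C@@H]1[C@@H](C)[C@H](O)C[C@H]1C2COC(C)(C)OC2
F7 | step 5 | (S)-4-(2,2-dimethyl-1,3-dioxan-5-yl)-2-iodocyclopent-2-en-1-one | O=C1C(I)=C[C@H](C2COC(C)(C)OC2)C1
F8 | step 5 | (R)-4-(2,2-dimethyl-1,3-dioxan-5-yl)-2-methylcyclopent-2-en-1-one | O=C1C(C)=C[C@H](C2COC(C)(C)OC2)C1
F9 | step 9 | methyl (E)-5,5-dimethoxypent-2-enoate | COC(OC)C/C=C/C(=O)OC
F10 | step 9 | (E)-5,5-dimethoxypent-2-enoic acid | COC(OC)C/C=C/C(=O)O
F11 | step 14 | (1R,2R,3S,4R)-4-(1,3-dihydroxypropan-2-yl)-3-({[(3S,4E)-3-(2,2-dimethoxyethyl)-4-(dimethoxymethyl)hex-4-enoyl]oxy}methyl)-2-methylcyclopentyl (3S,4E)-3-(2,2-dimethoxyethyl)-4-(dimethoxymethyl)hex-4-enoate | C/C=C(/C(OC)OC)[C@@H](CC(OC)OC)CC(=O)OC[C@@H]1[C@@H](C)[C@H](OC(=O)C[C@H](CC(OC)OC)/C(C(OC)OC)=C\C)C[C@H]1C(CO)CO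
A1 | alternative 1 | all-trans dimethyl 2-[4-(tert-butyldimethylsilyloxy)-2-formyl-3-methylcyclopentyl]malonate | O=C[C@@H]1[C@@H](C)[C@H](O[Si](C)(C)C(C)(C)C)C[C@H]1C(C(=O)OC)C(=O)OC
A2 | alternative 1 | dimethyl 2-[(3R,4R)-3-(tert-butyldimethylsilyloxy)-4-methyl-6-oxohexylidene]malonate | O=CC[C@@H](C)[C@H](O[Si](C)(C)C(C)(C)C)CC=C(C(=O)OC)C(=O)OC
A3 | alternative 2 | (S)-5-(2,2-dimethyl-1,3-dioxan-5-yl)-2-methylcyclopent-1-ene-1-carbaldehyde | O=CC1=C(C)CC[C@H]1C2COC(C)(C)OC2
A4 | alternative 2 | (R)-3-(2,2-dimethyl-1,3-dioxan-5-yl)-6-oxoheptanal | O=CC[C@@H](CCC(C)=O)C1COC(C)(C)OC1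
A5 | alternative 2 | (R)-limonene | CC1=CC[C@@H](CC1)C(C)=C
A6 | alternative 3 | (2R,3S,4S)-4-(2,2-dimethyl-1,3-dioxan-5-yl)-3-{[dimethyl(propan-2-yloxy)silyl]methyl}-2-methylcyclopentan-1-one | CC(C)O[Si](C)(C)C[C@@H]1[C@@H](C)C(=O)C[C@H]1C2COC(C)(C)OC2
A7 | alternative 3 | cis-3,5-diacetoxycyclopent-1-ene (meso) | CC(=O)O[C@@H]1C=C[C@H](OC(C)=O)C1
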